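The route rests on opening the dihydropyranone ring of the chromenedione across two opposite bonds: C2–C3 and the ring-fusion double bond C4a=C8a, which also opens the carbocycle. The feature used is the vinylogous ester O1–C8a=C4a–C4(=O): C4a and C3 flank the C4 carbonyl as a latent bis-nucleophile, while C8a and C2 flank O1 as two oxocarbenium-type electrophiles. The precursor is therefore acyclic, a 2-diazo-1,3,5-triketone whose quaternary stereocentre carries a divinyl acetal. One chiral Brønsted acid closes both rings: the diazo carbon captures the acetal-derived oxocarbenium ion (C4a=C8a, with loss of N2), then the surviving vinyl ether is protonated and the acetyl enol closes C2–C3.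

Key step: step 8

Remark: atom labels O1, C2, C3, C4, C4a, C5 to C8 and C8a follow the chromene numbering of the target.
Remark: compounds 1, 2, 6, 9, 10 and 15 are taken as commercial; the sense of induction of the chiral catalyst in step 1 is assumed by analogy, and the other enantiomer of that catalyst is used if it proves opposite; in step 8 one calibration run settles the choice of catalyst enantiomer.
Remark: the prenyl group is introduced last, because a prenyl alkene would compete with the weakly nucleophilic diazo carbon for the oxocarbenium ion in step 8.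

Step 1
Reactants: 1 tert-butyl 2-methyl-3-oxobutanoate; 2 geranyl bromide, (2E)-1-bromo-3,7-dimethylocta-2,6-diene
Product: 3 tert-butyl (2S,4E)-2-acetyl-2,5,9-trimethyldeca-4,8-dienoate
Conditions: (S,S)-N-spiro bis(binaphthyl)ammonium bromide with 3,4,5-trifluorophenyl groups at the 3,3'-positions (1 mol%), CsOH·H2O, toluene, −40 °C
Reagents that add atoms: geranyl bromide, CC(C)=CCC/C(C)=C/CBr
Why: Asymmetric phase-transfer alkylation, in which the chiral ammonium cation ion-pairs with the enolate of 1 and shields one face, so that SN2 attack on the allylic bromide should set the quaternary centre as S, helped by the bulky tert-butyl ester.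

Step 2
Reactants: 3
Product: 4 (2R,4E)-2-(1-hydroxyethyl)-2,5,9-trimethyldeca-4,8-dien-1-ol, both epimers at the secondary carbinol
Conditions: LiAlH4, THF, 0 °C to reflux; aq NaOH work-up
Reagents that add atoms: none
Why: Hydride reduction of ketone and tert-butyl ester should give the 1,3-diol; the quaternary centre has no hydrogen and is untouched, and the uncontrolled carbinol centre is removed again in step 3.

Step 3
Reactants: 4
Product: 5 (2R,4E)-2-acetyl-2,5,9-trimethyldeca-4,8-dienal
Conditions: Dess–Martin periodinane (2.5 equiv), CH2Cl2, 0 °C to rt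
Reagents that add atoms: none
Why: Dess–Martin oxidation of both alcohols should give the non-enolisable β-keto aldehyde under neutral conditions that leave the trisubstituted alkenes alone.

Step 4
Reactants: 5; 6 2-chloroethanol
Product: 7 (3R,5E)-3-[bis(2-chloroethoxy)methyl]-3,6,10-trimethylundeca-5,9-dien-2-one
Conditions: 2-chloroethanol (excess), pyridinium p-toluenesulfonate (cat.), benzene, reflux, Dean–Stark trap
Reagents that add atoms: 2-chloroethanol, OCCCl
Why: Acid-catalysed acetalisation should be chemoselective for the aldehyde over the hindered α-quaternary methyl ketone and is driven by azeotropic removal of water.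

Step 5
Reactants: 7
Product: 8 (3R,5E)-3-[bis(ethenyloxy)methyl]-3,6,10-trimethylundeca-5,9-dien-2-one
Conditions: KOtBu (3 equiv), THF, 0 to 40 °C
Reagents that add atoms: none
Why: Double E2 dehydrochlorination of the 2-chloroethyl ethers by the hindered alkoxide should give the divinyl acetal, which is stable to base; the ketone enolate that forms reversibly is reprotonated on work-up.

Step 6
Reactants: 9 2,5-dioxopyrrolidin-1-yl 3-oxobutanoate (N-hydroxysuccinimidyl acetoacetate); 10 4-acetamidobenzenesulfonyl azide
Product: 11 2,5-dioxopyrrolidin-1-yl 2-diazo-3-oxobutanoate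
Conditions: Et3N, MeCN, 0 °C to rt
Reagents that add atoms: 4-acetamidobenzenesulfonyl azide, CC(=O)Nc1ccc(cc1)S(=O)(=O)N=[N+]=[N-]
Why: Regitz diazo transfer to the active methylene of the acetoacetate, the active ester being inert to the tertiary amine.

Step 7
Reactants: 8; 11
Product: 12 (7R,9E)-7-[bis(ethenyloxy)methyl]-3-diazo-7,10,14-trimethylpentadeca-9,13-diene-2,4,6-trione
Conditions: LiN(SiMe3)2 (2.2 equiv), THF, −78 °C; then 11, −78 to −20 °C; aq NH4Cl
Reagents that add atoms: 2,5-dioxopyrrolidin-1-yl 2-diazo-3-oxobutanoate, CC(=O)C(=[N+]=[N-])C(=O)ON1C(=O)CCC1=O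
Why: Claisen-type C-acylation of the kinetic lithium enolate of the methyl ketone (its only enolisable position) by the active ester, the second equivalent of base deprotonating the product 1,3-diketone; the diazo group arrives already in place, so no choice between the two methylene groups arises.

Step 8
Reactants: 12
Product: 14 (2S,8R)-8-[(2E)-3,7-dimethylocta-2,6-dien-1-yl]-5-hydroxy-2,8-dimethyl-2,3-dihydro-4H-chromene-4,7(8H)-dione, via vinyl enol ether 13 (not isolated)
Conditions: 3,3'-bis(2,4,6-triisopropylphenyl)-1,1'-binaphthyl-2,2'-diyl N-triflylphosphoramide (10 mol%, the enantiomer that gives the required C2 configuration), toluene, 5 Å molecular sieves, slow argon purge, −40 °C to rt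
Reagents that add atoms: none
Why: Proposed new method: the chiral acid ionises the divinyl acetal (one vinyloxy arm leaves as acetaldehyde) to an O-vinyl oxocarbenium ion at C8a, which the diazo carbon C4a captures in a 6-exo-trig closure of the carbocycle; the diazonium ion then loses N2 with a 1,2-hydride shift and a proton, so that the C4a=C8a enol ether 13 forms at the correct oxidation level with the second vinyloxy group retained. The released acid next protonates the vinyl ether at its terminal carbon, and the enol carbon of the acetyl group (C3) closes onto the O1=C2 oxocarbenium ion in a 6-(enolendo)-endo-trig step. The closest known reaction types are the Roskamp homologation (diazo carbon plus aldehyde, nitrogen loss with hydride shift), here run on an oxocarbenium ion, and Prins or Mukaiyama-type additions of enols to oxocarbenium ions made by Brønsted-acid protonation of vinyl ethers. The only new stereocentre, C2, is set in the second closure by the chiral phosphoramide anion of the contact ion pair (catalyst control), because C8 is remote and its methyl and geranyl groups differ too little to bias the faces. The step needs capture of the C8a cation by the diazo carbon rather than by other nucleophiles, which the substrate secures because C4a is the only carbon that reaches C8a through a six-membered ring (the C6 methylene would close a four-membered ring, and addition of an enol oxygen is reversible); it also needs hydride rather than alkyl or alkoxy migration, which is favoured because only the hydride shift gives an oxygen-stabilised cation.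

Step 9
Reactants: 14; 15 3-methylbut-2-en-1-yl acetate (prenyl acetate)
Product: 16 (2S,8R)-8-[(2E)-3,7-dimethylocta-2,6-dien-1-yl]-5-hydroxy-2,8-dimethyl-6-(3-methylbut-2-en-1-yl)-2,3-dihydro-4H-chromene-4,7(8H)-dione
Conditions: Pd(PPh3)4 (5 mol%), Et3N, THF, rt to 50 °C
Reagents that add atoms: prenyl acetate, CC(=O)OCC=C(C)C
Why: Tsuji–Trost allylation, in which the soft enolate of the cyclic vinylogous acid attacks the less hindered terminus of the π-prenylpalladium complex at C6 and any O-prenyl ether re-ionises and funnels to the C-alkylated product; no stereocentre is formed or touched.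

Compound list
1 | tert-butyl 2-methyl-3-oxobutanoate | CC(=O)C(C)C(=O)OC(C)(C)C | starting material
2 | geranyl bromide, (2E)-1-bromo-3,7-dimethylocta-2,6-diene | CC(C)=CCC/C(C)=C/CBr | starting material
3 | tert-butyl (2S,4E)-2-acetyl-2,5,9-trimethyldeca-4,8-dienoate | CC(C)=CCC/C(C)=C/C[C@@](C(=O)OC(C)(C)C)(C)C(C)=O | intermediate
4 | (2R,4E)-2-(1-hydroxyethyl)-2,5,9-trimethyldeca-4,8-dien-1-ol, both carbinol epimers | CC(C)=CCC/C(C)=C/C[C@@](CO)(C)C(C)O | intermediate
5 | (2R,4E)-2-acetyl-2,5,9-trimethyldeca-4,8-dienal | CC(C)=CCC/C(C)=C/C[C@@](C=O)(C)C(C)=O | intermediate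
6 | 2-chloroethanol | OCCCl | starting material
7 | (3R,5E)-3-[bis(2-chloroethoxy)methyl]-3,6,10-trimethylundeca-5,9-dien-2-one | CC(C)=CCC/C(C)=C/C[C@@](C(OCCCl)OCCCl)(C)C(C)=O | intermediate
8 | (3R,5E)-3-[bis(ethenyloxy)methyl]-3,6,10-trimethylundeca-5,9-dien-2-one | CC(C)=CCC/C(C)=C/C[C@@](C(OC=C)OC=C)(C)C(C)=O | intermediate
9 | 2,5-dioxopyrrolidin-1-yl 3-oxobutanoate | CC(=O)CC(=O)ON1C(=O)CCC1=O | starting material
10 | 4-acetamidobenzenesulfonyl azide | CC(=O)Nc1ccc(cc1)S(=O)(=O)N=[N+]=[N-] | starting material
11 | 2,5-dioxopyrrolidin-1-yl 2-diazo-3-oxobutanoate | CC(=O)C(=[N+]=[N-])C(=O)ON1C(=O)CCC1=O | intermediate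
12 | (7R,9E)-7-[bis(ethenyloxy)methyl]-3-diazo-7,10,14-trimethylpentadeca-9,13-diene-2,4,6-trione | CC(C)=CCC/C(C)=C/C[C@@](C(OC=C)OC=C)(C)C(=O)CC(=O)C(=[N+]=[N-])C(C)=O | intermediate
13 | (6R)-4-acetyl-6-[(2E)-3,7-dimethylocta-2,6-dien-1-yl]-5-(ethenyloxy)-3-hydroxy-6-methylcyclohexa-2,4-dien-1-one, not isolated | CC(C)=CCC/C(C)=C/C[C@@]1(C)C(=O)C=C(O)C(C(C)=O)=C1OC=C | intermediate
14 | (2S,8R)-8-[(2E)-3,7-dimethylocta-2,6-dien-1-yl]-5-hydroxy-2,8-dimethyl-2,3-dihydro-4H-chromene-4,7(8H)-dione | CC(C)=CCC/C(C)=C/C[C@@]1(C)C(=O)C=C(O)C2=C1O[C@@H](C)CC2=O | intermediate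
15 | 3-methylbut-2-en-1-yl acetate | CC(=O)OCC=C(C)C | starting material
16 | (2S,8R)-8-[(2E)-3,7-dimethylocta-2,6-dien-1-yl]-5-hydroxy-2,8-dimethyl-6-(3-methylbut-2-en-1-yl)-2,3-dihydro-4H-chromene-4,7(8H)-dione | CC(C)=CCC/C(C)=C/C[C@@]1(C)C(=O)C(CC=C(C)C)=C(O)C2=C1O[C@@H](C)CC2=O | target

Total step count: 9. Longest linear sequence: 8 steps (1, 2, 3, 4, 5, 7, 8, 9); step 6 is a one-step branch.

Steps most likely to fail

Step 8. Several processes may defeat the domino:
- The first cation may be intercepted before the carbocycle closes, by attack of the C6 methylene or of the second vinyl ether on the protonated vinyl arm.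
- The weakly nucleophilic diazo carbon may add too slowly.
- The acetaldehyde unit may migrate between the two enol oxygens that flank the acyl group through a cyclic acetal before C2–C3 closes, which loses regiocontrol.
- Facial control at C2 by the counter-anion may be poor.

The fallback uses known chemistry only; it sets out from 3 and comes back at 16. Alkylation of the methyl ketone enolate of 3 (LiN(iPr)2, prenyl bromide) should give tert-butyl (2S,4E)-2,5,9-trimethyl-2-(5-methylhex-4-enoyl)deca-4,8-dienoate F1. C-Acetylation of its ketone enolate (LiN(iPr)2, 1-acetylimidazole) should give tert-butyl (2S,4E)-2-(2-acetyl-5-methylhex-4-enoyl)-2,5,9-trimethyldeca-4,8-dienoate F2. Dieckmann cyclisation of the dianion of F2 (LiN(iPr)2, 2 equiv) should give (6R)-6-[(2E)-3,7-dimethylocta-2,6-dien-1-yl]-6-methyl-2-(3-methylbut-2-en-1-yl)cyclohexane-1,3,5-trione F3, which keeps the stereocentre because the prenyl group makes the two sides of the ring different. Steglich acylation with (R)-3-[(tert-butyldimethylsilyl)oxy]butanoic acid (DCC, DMAP, with O-to-C acyl shift) should give (6R)-4-{(3R)-3-[(tert-butyldimethylsilyl)oxy]butanoyl}-6-[(2E)-3,7-dimethylocta-2,6-dien-1-yl]-3,5-dihydroxy-6-methyl-2-(3-methylbut-2-en-1-yl)cyclohexa-2,4-dien-1-one F4. HF·pyridine should free (6R)-6-[(2E)-3,7-dimethylocta-2,6-dien-1-yl]-3,5-dihydroxy-4-[(3R)-3-hydroxybutanoyl]-6-methyl-2-(3-methylbut-2-en-1-yl)cyclohexa-2,4-dien-1-one F5. Mitsunobu etherification (PPh3, diisopropyl azodicarboxylate) then closes the dihydropyranone with inversion at the carbinol carbon to 16. The regioisomer from closure on the other enol oxygen would have to be removed by chromatography.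

Step 1. Facial discrimination of the acyclic enolate may be insufficient (two enolate geometries, loose ion pair), and O-alkylation may compete. The fallback sets out from 1 and comes back at 3 by a chiral-enamine alkylation. Condensation of 1 with valine tert-butyl ester of the enantiomeric series that sets the quaternary centre as S (cat. TsOH, benzene, Dean–Stark trap) should give tert-butyl (2Z)-3-[(1-tert-butoxy-3-methyl-1-oxobutan-2-yl)amino]-2-methylbut-2-enoate F6. Deprotonation with LiN(iPr)2 in toluene (THF with HMPA would reverse the sense) and alkylation of the chelated lithio-enamine with 2 should give tert-butyl (2S,4E)-2-[N-(1-tert-butoxy-3-methyl-1-oxobutan-2-yl)ethanimidoyl]-2,5,9-trimethyldeca-4,8-dienoate F7. Hydrolysis with aqueous acetic acid returns 3 and releases the auxiliary.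

Step 7. The enolate may add to the terminal diazo nitrogen or to the acetyl carbonyl of 11 (acetyl transfer) instead of the active ester carbonyl, or may be acylated on oxygen. The fallback sets out from 8 and comes back at 12 in two known operations. Acetoacetylation of the lithium enolate of 8 with diketene should give (7R,9E)-7-[bis(ethenyloxy)methyl]-7,10,14-trimethylpentadeca-9,13-diene-2,4,6-trione F8. Regitz diazo transfer with 10 (1 equiv, Et3N, MeCN) then installs the diazo group, the less hindered C3 methylene being expected to react in preference to C5.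

Further compounds
F1 | step 8 | tert-butyl (2S,4E)-2,5,9-trimethyl-2-(5-methylhex-4-enoyl)deca-4,8-dienoate | CC(C)=CCC/C(C)=C/C[C@@](C(=O)OC(C)(C)C)(C)C(=O)CCC=C(C)C
F2 | step 8 | tert-butyl (2S,4E)-2-(2-acetyl-5-methylhex-4-enoyl)-2,5,9-trimethyldeca-4,8-dienoate | CC(C)=CCC/C(C)=C/C[C@@](C(=O)OC(C)(C)C)(C)C(=O)C(CC=C(C)C)C(C)=O
F3 | step 8 | (6R)-6-[(2E)-3,7-dimethylocta-2,6-dien-1-yl]-6-methyl-2-(3-methylbut-2-en-1-yl)cyclohexane-1,3,5-trione | CC(C)=CCC/C(C)=C/C[C@@]1(C)C(=O)C(CC=C(C)C)C(=O)CC1=O
F4 | step 8 | (6R)-4-{(3R)-3-[(tert-butyldimethylsilyl)oxy]butanoyl}-6-[(2E)-3,7-dimethylocta-2,6-dien-1-yl]-3,5-dihydroxy-6-methyl-2-(3-methylbut-2-en-1-yl)cyclohexa-2,4-dien-1-one | CC(C)=CCC/C(C)=C/C[C@@]1(C)C(=O)C(CC=C(C)C)=C(O)C(C(=O)C[C@@H](C)O[Si](C)(C)C(C)(C)C)=C1O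
F5 | step 8 | (6R)-6-[(2E)-3,7-dimethylocta-2,6-dien-1-yl]-3,5-dihydroxy-4-[(3R)-3-hydroxybutanoyl]-6-methyl-2-(3-methylbut-2-en-1-yl)cyclohexa-2,4-dien-1-one | CC(C)=CCC/C(C)=C/C[C@@]1(C)C(=O)C(CC=C(C)C)=C(O)C(C(=O)C[C@@H](C)O)=C1O
F6 | step 1 | tert-butyl (2Z)-3-[(1-tert-butoxy-3-methyl-1-oxobutan-2-yl)amino]-2-methylbut-2-enoate, one enantiomer (the SMILES of F6 and F7 omit the configuration of the valine unit) | C/C(NC(C(C)C)C(=O)OC(C)(C)C)=C(\C)C(=O)OC(C)(C)C
F7 | step 1 | tert-butyl (2S,4E)-2-[N-(1-tert-butoxy-3-methyl-1-oxobutan-2-yl)ethanimidoyl]-2,5,9-trimethyldeca-4,8-dienoate, imine geometry not defined | CC(C)=CCC/C(C)=C/C[C@@](C(=O)OC(C)(C)C)(C)C(C)=NC(C(C)C)C(=O)OC(C)(C)C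
F8 | step 7 | (7R,9E)-7-[bis(ethenyloxy)methyl]-7,10,14-trimethylpentadeca-9,13-diene-2,4,6-trione | CC(C)=CCC/C(C)=C/C[C@@](C(OC=C)OC=C)(C)C(=O)CC(=O)CC(C)=O
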